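With the chain numbered from the benzylic carbon C1, the oxygen on C5 is tied temporarily to C1, turning the acyclic syn-3,5-diol into a 2-aryl-6-propyl tetrahydropyran (ring atoms O, C1–C5). One catalytic asymmetric hetero-Diels–Alder reaction between a 2-silyloxy diene (C2–C8) and a vanillin carbonate (C1) forms C1–C2 and C5–O, closes that ring and sets C5 absolutely. The chair then dictates C3, and the benzylic C1–O bond, para to the phenol oxygen, is finally erased by ionic hydrogenation. The phenol travels as a tert-butyl carbonate: electron-poor during the cycloaddition, removed by the very acid that opens the ring, where an acetate would stay and retard ionisation.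

Key step: step 2

Assumption: the ligand antipode from (1S,2R)-1-amino-2-indanol is taken to direct the diene to the Si face of the aldehyde, by analogy with Re-face addition in the (1R,2S) series; if the sense is opposite here, the (1R,2S) ligand is used and nothing else changes.
Assumption: the vanillin tert-butyl carbonate is taken as a purchased compound.
Notation: C1–C8 are the octane-chain carbons of the target, C1 being benzylic. CrCl(L) is the chloride complex of trivalent chromium with L = C27H29NO2, the dianion of the Schiff base from 3-(1-adamantyl)-2-hydroxy-5-methylbenzaldehyde and (1S,2R)-1-amino-2-indanol.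

Step 1
Reactants: 1 (E)-hept-3-en-2-one; 2 triethylsilyl trifluoromethanesulfonate
Product: 3 (E)-2-(triethylsilyloxy)hepta-1,3-diene
Conditions: Et3SiOSO2CF3 (1.2 equiv), Et3N (2 equiv), Et2O, −78 to 0 °C
Reagents that add atoms: triethylsilyl trifluoromethanesulfonate (compound 2), CC[Si](CC)(CC)OS(=O)(=O)C(F)(F)F
Why: Silyl enol ether formation by soft enolisation: the silyl triflate activates the carbonyl oxygen and Et3N removes a proton from the accessible methyl group, so the cross-conjugated 2-silyloxy diene should form with the (E)-alkene untouched.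

Step 2
Reactants: 3 (E)-2-(triethylsilyloxy)hepta-1,3-diene; 4 tert-butyl (4-formyl-2-methoxyphenyl) carbonate
Product: 5 tert-butyl {2-methoxy-4-[(2S,6S)-6-propyl-4-(triethylsilyloxy)-3,6-dihydro-2H-pyran-2-yl]phenyl} carbonate (2,6-cis)
Conditions: CrCl(L) [L = C27H29NO2 Schiff-base dianion] (5 mol%), powdered 4 Å molecular sieves, acetone, rt (diene 1.5 equiv)
Reagents that add atoms: none
Why: The trivalent chromium centre binds the aldehyde oxygen as a Lewis acid, and the diene adds in a concerted but asynchronous [4+2] event in which its nucleophilic CH2 terminus (C2) bonds to the carbonyl carbon (C1) ahead of C5–O closure. The closest known reaction type is the catalytic asymmetric hetero-Diels–Alder reaction of 2-silyloxy dienes with aldehydes under tridentate Schiff-base chromium chloride complexes, in which aryl aldehydes are the less reactive partners. The dihydropyran (ring atoms O, C1, C2, C3, C4, C5) is closed by intermolecular cycloaddition, both ring bonds arising suprafacially in one step with no separate cyclisation. C1 is set by catalyst-controlled Si-face addition to the bound aldehyde, and C5 by the endo transition state acting on the (E)-alkene, which places aryl and propyl cis. Regiochemistry follows from the silyloxy group on C3, which makes C2 the nucleophilic terminus, and the required enantio- and endo-selectivity rest on the ligand pocket. The electron-withdrawing carbonate on the phenol keeps the carbonyl electrophilic enough for this weakly nucleophilic diene and is inert to the mild Lewis acid.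

Step 3
Reactants: 5 tert-butyl {2-methoxy-4-[(2S,6S)-6-propyl-4-(triethylsilyloxy)-3,6-dihydro-2H-pyran-2-yl]phenyl} carbonate
Product: 6 tert-butyl {2-methoxy-4-[(2S,6S)-4-oxo-6-propyltetrahydro-2H-pyran-2-yl]phenyl} carbonate
Conditions: 1 M aq. HCl, THF, 0 °C
Reagents that add atoms: none
Why: Acid-catalysed hydrolysis of a silyl enol ether: protonation at C4 and loss of silicon to water release the C3 ketone, C1 and C5 are not enolisable positions, the aryl tert-butyl carbonate should tolerate brief cold dilute acid, and any trans isomer is removed by chromatography at this stage.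

Step 4
Reactants: 6 tert-butyl {2-methoxy-4-[(2S,6S)-4-oxo-6-propyltetrahydro-2H-pyran-2-yl]phenyl} carbonate
Product: 7 tert-butyl {4-[(2S,4S,6S)-4-hydroxy-6-propyltetrahydro-2H-pyran-2-yl]-2-methoxyphenyl} carbonate (hydroxyl axial)
Conditions: LiBH(s-Bu)3 (1.2 equiv), THF, −78 °C; then aq. NH4Cl
Reagents that add atoms: none
Why: Diastereoselective ketone reduction with a bulky trialkylborohydride: in the chair with aryl and propyl both equatorial the reagent avoids the axial trajectory flanked by the axial C1–H and C5–H and delivers hydride equatorially, so the new C3 hydroxyl is axial and trans to propyl, which corresponds to (3R) and the 3,5-syn diol, while the hindered carbonate reacts far more slowly than the ketone at −78 °C.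

Step 5
Reactants: 7 tert-butyl {4-[(2S,4S,6S)-4-hydroxy-6-propyltetrahydro-2H-pyran-2-yl]-2-methoxyphenyl} carbonate
Product: 9 (3R,5S)-1-(4-hydroxy-3-methoxyphenyl)octane-3,5-diol, via phenol-tetrahydropyranol 8 (not isolated)
Conditions: Et3SiH (5 equiv), CF3CO2H–CH2Cl2 (1:4), 0 °C to rt; then NaHCO3, MeOH–H2O
Reagents that add atoms: none
Why: Ionic hydrogenation of a benzylic ether: CF3CO2H first cleaves the tert-butyl carbonate (2-methylpropene and CO2 lost, Et3SiH scavenging any tert-butyl cation), the liberated para-hydroxyl then lets the protonated C1–O bond ionise to a quinone-methide-like benzylic cation, and hydride transfer from Et3SiH converts C1 into CH2 without touching C3 or C5, the mild basic methanol work-up removing any trifluoroacetate or silyl groups from the hydroxyls.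

Step 6
Reactants: 9 (3R,5S)-1-(4-hydroxy-3-methoxyphenyl)octane-3,5-diol; 10 acetic anhydride
Product: 12 (3R,5S)-1-(4-hydroxy-3-methoxyphenyl)octane-3,5-diyl diacetate, via triacetate 11 (not isolated)
Conditions: Ac2O (3.6 equiv), Et3N (6 equiv), DMAP (0.1 equiv), CH2Cl2, 0 °C to rt; then pyrrolidine (3 equiv), 0 °C to rt
Reagents that add atoms: acetic anhydride (compound 10), CC(=O)OC(C)=O
Why: DMAP-catalysed acetylation of all three hydroxyls followed in the same flask by chemoselective aminolysis of the aryl ester: phenoxide is a much better leaving group than a secondary alkoxide, so pyrrolidine, which also consumes the surplus anhydride, should cleave only the phenolic acetate and leave the C3 and C5 acetates and their configurations intact.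

Compound list
1 | (E)-hept-3-en-2-one | CCC/C=C/C(C)=O | starting material
2 | triethylsilyl trifluoromethanesulfonate | CC[Si](CC)(CC)OS(=O)(=O)C(F)(F)F | starting material
3 | (E)-2-(triethylsilyloxy)hepta-1,3-diene | C=C(O[Si](CC)(CC)CC)/C=C/CCC | intermediate
4 | tert-butyl (4-formyl-2-methoxyphenyl) carbonate (O-Boc vanillin) | CC(C)(C)OC(=O)Oc1ccc(C=O)cc1OC | starting material
5 | tert-butyl {2-methoxy-4-[(2S,6S)-6-propyl-4-(triethylsilyloxy)-3,6-dihydro-2H-pyran-2-yl]phenyl} carbonate (2,6-cis) | CCC[C@H]1C=C(O[Si](CC)(CC)CC)C[C@@H](c2ccc(OC(=O)OC(C)(C)C)c(OC)c2)O1 | intermediate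
6 | tert-butyl {2-methoxy-4-[(2S,6S)-4-oxo-6-propyltetrahydro-2H-pyran-2-yl]phenyl} carbonate | CCC[C@H]1CC(=O)C[C@@H](c2ccc(OC(=O)OC(C)(C)C)c(OC)c2)O1 | intermediate
7 | tert-butyl {4-[(2S,4S,6S)-4-hydroxy-6-propyltetrahydro-2H-pyran-2-yl]-2-methoxyphenyl} carbonate (hydroxyl axial, trans to aryl and propyl) | CCC[C@H]1C[C@H](O)C[C@@H](c2ccc(OC(=O)OC(C)(C)C)c(OC)c2)O1 | intermediate
8 | (2S,4S,6S)-2-(4-hydroxy-3-methoxyphenyl)-6-propyltetrahydro-2H-pyran-4-ol | CCC[C@H]1C[C@H](O)C[C@@H](c2ccc(O)c(OC)c2)O1 | intermediate (not isolated)
9 | (3R,5S)-1-(4-hydroxy-3-methoxyphenyl)octane-3,5-diol | CCC[C@@H](C[C@@H](CCc1ccc(O)c(OC)c1)O)O | intermediate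
10 | acetic anhydride | CC(=O)OC(C)=O | starting material
11 | (3R,5S)-1-(4-acetoxy-3-methoxyphenyl)octane-3,5-diyl diacetate | CCC[C@@H](C[C@@H](CCc1ccc(OC(C)=O)c(OC)c1)OC(C)=O)OC(C)=O | intermediate (not isolated)
12 | (3R,5S)-1-(4-hydroxy-3-methoxyphenyl)octane-3,5-diyl diacetate (CNP0240815.2) | CCC[C@@H](C[C@@H](CCc1ccc(O)c(OC)c1)OC(C)=O)OC(C)=O | target

Total step count: 6.
Longest linear sequence: 6 steps (1 → 3 → 5 → 6 → 7 → 9 → 12).

Steps most likely to fail

Step 2. The aromatic aldehyde may react sluggishly with the weakly nucleophilic diene, with competing diene hydrolysis and erosion of enantio- or endo-selectivity. The fallback sets out from 1 and 4 and returns at 6, making the same two bonds stepwise. The diisopinocampheylboron enolate of 1 (Ipc2BCl antipode chosen for Si-face addition, Et3N, Et2O, −78 °C) should add to 4 in an aldol reaction to give tert-butyl {4-[(1S,4E)-1-hydroxy-3-oxooct-4-en-1-yl]-2-methoxyphenyl} carbonate F1. A catalytic amount of camphorsulfonic acid in CH2Cl2 should then close the ring by reversible 6-endo oxa-Michael addition of the C1 hydroxyl to C5, and thermodynamic control favours the diequatorial cis ketone 6.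

Step 5. The benzylic cation may be diverted before the silane reaches it, by internal 1,5-hydride transfer from C5–H, Friedel–Crafts oligomerisation or ring tert-butylation. The fallback sets out from 7 and returns at 12, cleaving C1–O without a cation. Heterogeneous hydrogenolysis (H2, Pd(OH)2 on carbon, EtOH, a little AcOH) should give tert-butyl {4-[(3R,5S)-3,5-dihydroxyoctyl]-2-methoxyphenyl} carbonate F2. Acetylation (Ac2O, pyridine, DMAP) then gives (3R,5S)-1-{4-[(tert-butoxycarbonyl)oxy]-3-methoxyphenyl}octane-3,5-diyl diacetate F3. CF3CO2H in CH2Cl2 at 0 °C removes the carbonate and delivers 12 directly, with no selective deacetylation needed.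

Step 6. Discrimination between the phenolic and the alkyl acetates may be incomplete in the one-flask protocol, through over-cleavage or partial acetylation of the hindered secondary hydroxyls. The fallback sets out from 9 and returns at 12, differentiating the phenol by alkylation instead of by ester reactivity. Phenol-selective Williamson etherification (BnBr, K2CO3, acetone) should give (3R,5S)-1-[4-(benzyloxy)-3-methoxyphenyl]octane-3,5-diol F4. Acetylation (Ac2O, pyridine, DMAP) gives (3R,5S)-1-[4-(benzyloxy)-3-methoxyphenyl]octane-3,5-diyl diacetate F5. Hydrogenolysis (H2, Pd on carbon, EtOAc) then frees the phenol to give 12.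

Further compounds
F1 | step 2 | tert-butyl {4-[(1S,4E)-1-hydroxy-3-oxooct-4-en-1-yl]-2-methoxyphenyl} carbonate | CCC/C=C/C(=O)C[C@H](O)c1ccc(OC(=O)OC(C)(C)C)c(OC)c1
F2 | step 5 | tert-butyl {4-[(3R,5S)-3,5-dihydroxyoctyl]-2-methoxyphenyl} carbonate | CCC[C@@H](C[C@@H](CCc1ccc(OC(=O)OC(C)(C)C)c(OC)c1)O)O
F3 | step 5 | (3R,5S)-1-{4-[(tert-butoxycarbonyl)oxy]-3-methoxyphenyl}octane-3,5-diyl diacetate | CCC[C@@H](C[C@@H](CCc1ccc(OC(=O)OC(C)(C)C)c(OC)c1)OC(C)=O)OC(C)=O
F4 | step 6 | (3R,5S)-1-[4-(benzyloxy)-3-methoxyphenyl]octane-3,5-diol | CCC[C@@H](C[C@@H](CCc1ccc(OCc2ccccc2)c(OC)c1)O)O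
F5 | step 6 | (3R,5S)-1-[4-(benzyloxy)-3-methoxyphenyl]octane-3,5-diyl diacetate | CCC[C@@H](C[C@@H](CCc1ccc(OCc2ccccc2)c(OC)c1)OC(C)=O)OC(C)=O
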